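**Retrosynthetic overview**

- Feature: in the phenol ring (C1–OH, C2–OAr, C3–Br, C4–Br, C5–H, C6–Br) the Br/Br/H/Br set sits on the four contiguous carbons C3–C6, and both oxygens sit on the adjacent pair C1–C2.
- Key disconnection: C2–C3 and C1–C6. This gives 2,3,5-tribromothiophene 1,1-dioxide (C3–C6, with SO2 as a traceless bridge) and the silyl ketene acetal of methyl (2,4-dibromophenoxy)acetate (C1–C2, an aryloxyketene equivalent).
- The diaryl ether oxygen is installed before the ring exists, as an alkyl aryl ether from 2,4-dibromophenol and methyl bromoacetate. The dioxide comes from 2,3,5-tribromothiophene by S-oxidation.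
- Ring order: the dibromophenyl ring is bought. The phenol ring is the only ring formed, in the last step, with all five bromines already in place.

Key step: step 4

Remark on the chemistry: the target is achiral. The E/Z geometry of the ketene acetal and the sp3 centres of the cycloadducts are erased on aromatisation, so they are left unspecified.

**Route**

Step 1
Reactants: 1 2,3,5-tribromothiophene
Product: 3 2,3,5-tribromothiophene 1,1-dioxide, via tribromothiophene sulfoxide 2 (not isolated)
Conditions: H2O2 (85%), (CF3CO)2O, MeCN, 0 °C → rt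
Reagents that add atoms: peroxytrifluoroacetic acid, OOC(=O)C(F)(F)F, formed in the flask from hydrogen peroxide (OO) and trifluoroacetic anhydride (O=C(OC(=O)C(F)(F)F)C(F)(F)F)
Why: Electrophilic S-oxidation by peroxytrifluoroacetic acid, a peracid strong enough for electron-poor polyhalothiophenes, should take the sulfide through the sulfoxide to the sulfone, and the two α-bromines should keep the dioxide from Diels–Alder self-dimerisation.

Step 2
Reactants: 4 2,4-dibromophenol; 5 methyl bromoacetate
Product: 6 methyl 2-(2,4-dibromophenoxy)acetate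
Conditions: K2CO3, acetone, reflux
Reagents that add atoms: none
Why: Williamson ether synthesis, in which the phenoxide (pKa of the phenol near 8) displaces bromide from the activated primary α-bromo ester by SN2 while the aryl bromides are inert to K2CO3.

Step 3
Reactants: 6 methyl 2-(2,4-dibromophenoxy)acetate
Product: 8 1-methoxy-1-(trimethylsilyloxy)-2-(2,4-dibromophenoxy)ethene (E/Z mixture), via lithium ester enolate 7 (not isolated)
Conditions: LiN(SiMe3)2, Me3SiCl, THF, −78 °C → rt (base added to ester and silyl chloride); pentane, filtration, used crude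
Reagents that add atoms: chlorotrimethylsilane, C[Si](C)(C)Cl
Why: Kinetic ester enolisation and O-silylation with internal quench gives the silyl ketene acetal, since LiN(SiMe3)2 is basic enough for the aryloxy-acidified α-CH2 but too weak to metalate the bromoarene C–H bonds, and immediate trapping suppresses Claisen self-condensation.

Step 4
Reactants: 3 2,3,5-tribromothiophene 1,1-dioxide; 8 1-methoxy-1-(trimethylsilyloxy)-2-(2,4-dibromophenoxy)ethene
Product: 12 3,4,6-tribromo-2-(2,4-dibromophenoxy)phenol, via bridged sulfone cycloadduct 9 (not isolated), via cyclohexadiene silyl methyl ketal 10 (not isolated), via cyclohexadienone tautomer 11 (not isolated)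
Conditions: PhMe, 0 → 50 °C (−SO2); then 1 M HCl, THF, rt
Reagents that add atoms: none
Why: The electron-poor dioxide (diene LUMO) and the electron-rich ketene acetal (HOMO) should combine in an asynchronous inverse-electron-demand Diels–Alder reaction, after which bridged sulfone 9 loses SO2 by cheletropic extrusion to diene 10 and aqueous acid cleaves the silyl methyl ketal to dienone 11, which tautomerises to the phenol. The closest known reaction type is the annulation of halogenated thiophene 1,1-dioxides with enol-ether-type alkenes followed by SO2 loss and aromatisation, here with a ketene acetal serving as an aryloxyketene equivalent. The phenol ring closes by intermolecular [4+2] cycloaddition, the two new σ-bonds (C2–C3 and C1–C6 of the target) joining the diene termini to the two alkene carbons. No stereocentre survives, because the sp3 centres of 9 and 10 are erased on aromatisation, so neither endo/exo selectivity nor alkene geometry matters. The step needs the nucleophilic, aryloxy-bearing carbon to bond to thiophene C2; this should be favoured because the developing allyl-anion character then rests on C3 and C5, both brominated and C5 also α to the sulfonyl group, and because the bulkier acetal carbon then meets C5, whose neighbour C4 carries only hydrogen. The aryloxy group should be retained because the only sp3 carbons of 10 are the ketal carbon and the aryloxy-bearing CH, so aromatisation can only remove the ketal oxygens.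

**Compound list**

1 | 2,3,5-tribromothiophene | Brc1cc(Br)c(Br)s1 | starting material
2 | 2,3,5-tribromothiophene 1-oxide | O=S1C(Br)=C(Br)C=C1Br | intermediate
3 | 2,3,5-tribromothiophene 1,1-dioxide | O=S1(=O)C(Br)=C(Br)C=C1Br | intermediate
4 | 2,4-dibromophenol | Oc1ccc(Br)cc1Br | starting material
5 | methyl bromoacetate | COC(=O)CBr | starting material
6 | methyl 2-(2,4-dibromophenoxy)acetate | COC(=O)COc1ccc(Br)cc1Br | intermediate
7 | lithium enolate of methyl 2-(2,4-dibromophenoxy)acetate | [Li+].COC([O-])=COc1ccc(Br)cc1Br | intermediate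
8 | 1-methoxy-1-(trimethylsilyloxy)-2-(2,4-dibromophenoxy)ethene (E/Z mixture) | COC(O[Si](C)(C)C)=COc1ccc(Br)cc1Br | intermediate
9 | 1,2,4-tribromo-6-(2,4-dibromophenoxy)-5-methoxy-5-(trimethylsilyloxy)-7-thiabicyclo[2.2.1]hept-2-ene 7,7-dioxide (racemic diastereomer mixture) | O=S1(=O)C2(Br)C(Br)=CC1(Br)C(OC)(O[Si](C)(C)C)C2Oc1ccc(Br)cc1Br | intermediate
10 | 1,3,4-tribromo-5-(2,4-dibromophenoxy)-6-methoxy-6-(trimethylsilyloxy)cyclohexa-1,3-diene (racemic diastereomer mixture) | COC1(O[Si](C)(C)C)C(Br)=CC(Br)=C(Br)C1Oc1ccc(Br)cc1Br | intermediate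
11 | 2,4,5-tribromo-6-(2,4-dibromophenoxy)cyclohexa-2,4-dien-1-one (racemic) | O=C1C(Br)=CC(Br)=C(Br)C1Oc1ccc(Br)cc1Br | intermediate
12 | 3,4,6-tribromo-2-(2,4-dibromophenoxy)phenol | Oc1c(Br)cc(Br)c(Br)c1Oc1ccc(Br)cc1Br | target

**Step count**

Total steps: 4. Longest linear sequence: 3 steps (4 → 6 → 8 → 12); the dioxide branch (1 → 3) is one step.

**Steps most likely to fail, with fallbacks**

Step 4. Three things may go wrong:
- The first C–C bond may form at thiophene C5 instead of C2, which would lead to the regioisomeric phenol.
- The dipolar adduct may collapse by silyl transfer (Mukaiyama–Michael pathway) instead of closing the ring.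
- The ketal may aromatise by loss of trimethylsilanol, which would leave a methyl ether.

The fallback sets out from 4 and comes back at 12, building the ring substitution by directed arene chemistry. SNAr of 4 with 2-fluoro-1-methoxy-3-nitrobenzene (COc1cccc([N+](=O)[O-])c1F; K2CO3, DMF, 90 °C) should give 2-(2,4-dibromophenoxy)-1-methoxy-3-nitrobenzene F1. Reduction with Fe powder and NH4Cl (aqueous EtOH, 80 °C) should give 2-(2,4-dibromophenoxy)-3-methoxyaniline F2 without touching the aryl bromides. N-Bromosuccinimide (2 equiv, MeCN, 0 °C) should brominate ortho and para to the amino group, positions also activated by the methoxy group, to give 4,6-dibromo-2-(2,4-dibromophenoxy)-3-methoxyaniline F3. Sandmeyer bromination (t-BuONO, CuBr2, MeCN, 0 → 60 °C) through 4,6-dibromo-2-(2,4-dibromophenoxy)-3-methoxybenzenediazonium bromide F4 should put the third bromine on the former amine carbon and give 1,2,5-tribromo-3-(2,4-dibromophenoxy)-4-methoxybenzene F5. BBr3 (CH2Cl2, −78 → 0 °C) should then cleave the methyl ether to 12. The same BBr3 treatment would also convert any F5 that step 4 forms through loss of trimethylsilanol.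

Step 1. Oxidation may stall at the sulfoxide, whose self-dimerisation then consumes material, or the dioxide may degrade in the strongly acidic peracid medium.

The fallback sets out from 1 and comes back at 3, oxidising a more electron-rich, shielded thiophene and restoring the bromines afterwards. Bromine–lithium exchange at the α-position next to the 3-bromine (n-BuLi, THF, −78 °C) should give 3,5-dibromothiophen-2-yllithium F6, which Me3SiCl traps as 3,5-dibromo-2-(trimethylsilyl)thiophene F7. A second α-exchange (n-BuLi, THF, −78 °C) should give 4-bromo-5-(trimethylsilyl)thiophen-2-yllithium F8, trapped by Me3SiCl as 3-bromo-2,5-bis(trimethylsilyl)thiophene F9. mCPBA (CH2Cl2, rt) should oxidise this to 3-bromo-2,5-bis(trimethylsilyl)thiophene 1,1-dioxide F10. Ipso-bromodesilylation of both C–Si bonds (Br2, AgBF4, CH2Cl2, 0 °C) should then return 3.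

Step 3. The trimethylsilyl group may be lost by hydrolysis during isolation, the enolate may be silylated on carbon, or the lithium enolate may undergo Claisen self-condensation.

The fallback sets out from 6 and comes back at 11, and so at 12. Soft enolisation without a metal amide (t-BuMe2SiOTf, Et3N, CH2Cl2, 0 °C → rt) should give the more robust 1-(tert-butyldimethylsilyloxy)-1-methoxy-2-(2,4-dibromophenoxy)ethene F11. Under the thermal conditions of step 4 this should react with 3 to give the tert-butyldimethylsilyl analogue of the bridged sulfone F12 and, after loss of SO2, the cyclohexadiene tert-butyldimethylsilyl methyl ketal F13. Bu4NF with AcOH (THF, 0 °C) should desilylate F13 to dienone 11, which tautomerises to 12.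

**Further compounds**

F1 | step 4 | 2-(2,4-dibromophenoxy)-1-methoxy-3-nitrobenzene | COc1cccc([N+](=O)[O-])c1Oc1ccc(Br)cc1Br
F2 | step 4 | 2-(2,4-dibromophenoxy)-3-methoxyaniline | COc1cccc(N)c1Oc1ccc(Br)cc1Br
F3 | step 4 | 4,6-dibromo-2-(2,4-dibromophenoxy)-3-methoxyaniline | COc1c(Br)cc(Br)c(N)c1Oc1ccc(Br)cc1Br
F4 | step 4 | 4,6-dibromo-2-(2,4-dibromophenoxy)-3-methoxybenzenediazonium bromide | COc1c(Br)cc(Br)c([N+]#N)c1Oc1ccc(Br)cc1Br.[Br-]
F5 | step 4 | 1,2,5-tribromo-3-(2,4-dibromophenoxy)-4-methoxybenzene | COc1c(Br)cc(Br)c(Br)c1Oc1ccc(Br)cc1Br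
F6 | step 1 | 3,5-dibromothiophen-2-yllithium | [Li]c1sc(Br)cc1Br
F7 | step 1 | 3,5-dibromo-2-(trimethylsilyl)thiophene | C[Si](C)(C)c1sc(Br)cc1Br
F8 | step 1 | 4-bromo-5-(trimethylsilyl)thiophen-2-yllithium | [Li]c1cc(Br)c(s1)[Si](C)(C)C
F9 | step 1 | 3-bromo-2,5-bis(trimethylsilyl)thiophene | C[Si](C)(C)c1cc(Br)c(s1)[Si](C)(C)C
F10 | step 1 | 3-bromo-2,5-bis(trimethylsilyl)thiophene 1,1-dioxide | C[Si](C)(C)C1=CC(Br)=C([Si](C)(C)C)S1(=O)=O
F11 | step 3 | 1-(tert-butyldimethylsilyloxy)-1-methoxy-2-(2,4-dibromophenoxy)ethene (E/Z mixture) | COC(O[Si](C)(C)C(C)(C)C)=COc1ccc(Br)cc1Br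
F12 | step 3 | 1,2,4-tribromo-5-(tert-butyldimethylsilyloxy)-6-(2,4-dibromophenoxy)-5-methoxy-7-thiabicyclo[2.2.1]hept-2-ene 7,7-dioxide (racemic diastereomer mixture) | O=S1(=O)C2(Br)C(Br)=CC1(Br)C(OC)(O[Si](C)(C)C(C)(C)C)C2Oc1ccc(Br)cc1Br
F13 | step 3 | 1,3,4-tribromo-6-(tert-butyldimethylsilyloxy)-5-(2,4-dibromophenoxy)-6-methoxycyclohexa-1,3-diene (racemic diastereomer mixture) | COC1(O[Si](C)(C)C(C)(C)C)C(Br)=CC(Br)=C(Br)C1Oc1ccc(Br)cc1Br
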